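The dihydrofuran ring is disconnected at O1–C7a and C3a–C3: benzo ring A becomes a benzyne and O1–C2–C3 an enantiopure trans-diaryl oxirane. In one operation the aryne inserts into the benzylic C3–O bond of the epoxide, which closes the five-membered ring and carries both stereocentres into the product. The step exploits the fact that C7a and C3a are adjacent carbons of ring A, while O1, C2 and C3 are the three atoms of a stilbene oxide. Its precursors are a 3-chloro-4-styryl-2-silylaryl triflate and the (2R,3R)-epoxide from Shi epoxidation; a C4 chlorine and catechol mesylates steer both regiochemistries and are removed afterwards.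

Key step: step 8

Remark: the target is the trans-(2S,3S)-2,3-diaryl-2,3-dihydro-1-benzofuran (numbering O1, C2, C3, C3a, C4 to C7, C7a; ring A is the benzo ring); compounds 1, 3 and 6 and all reagents named are taken as commercial.

Step 1
Reactants: 1 4-bromobenzene-1,2-diol
Product: 2 4-bromo-1,2-phenylene dimethanesulfonate
Conditions: MsCl, Et3N, CH2Cl2, 0 °C to rt
Reagents that add atoms: methanesulfonyl chloride, CS(=O)(=O)Cl
Why: Base-mediated O-sulfonylation of both phenols; the mesylates serve later as electron-withdrawing protecting groups that decide which epoxide C–O bond breaks.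

Step 2
Reactants: 2 4-bromo-1,2-phenylene dimethanesulfonate; 3 1-ethenyl-3,5-dimethoxybenzene
Product: 4 4-[(E)-2-(3,5-dimethoxyphenyl)ethenyl]-1,2-phenylene dimethanesulfonate
Conditions: Pd(OAc)2 (cat.), P(o-tol)3, Et3N, DMF, 100 °C
Reagents that add atoms: none
Why: Mizoroki–Heck reaction, in which oxidative addition into the C–Br bond, syn-insertion of the styrene and syn-β-hydride elimination should give the (E)-stilbene while the aryl mesylates stay inert to this catalyst.

Step 3
Reactants: 4 4-[(E)-2-(3,5-dimethoxyphenyl)ethenyl]-1,2-phenylene dimethanesulfonate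
Product: 5 4-[(2R,3R)-3-(3,5-dimethoxyphenyl)oxiran-2-yl]-1,2-phenylene dimethanesulfonate
Conditions: D-fructose-derived Shi ketone (30 mol%), Oxone (2KHSO5·KHSO4·K2SO4), K2CO3, Bu4NHSO4, MeCN/CH2(OMe)2, aq. Na2B4O7–Na2EDTA buffer, 0 °C
Reagents that add atoms: potassium peroxymonosulfate, [K+].[O-]S(=O)(=O)OO
Why: Shi asymmetric epoxidation, in which the chiral dioxirane from the D-fructose-derived ketone delivers oxygen through a spiro transition state to one face of the trans-alkene and so sets both stereocentres as (2R,3R), the sense known for trans-stilbene; the epoxide carries no para donor and should survive the basic medium, and recrystallisation can raise the enantiomeric purity.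

Step 4
Reactants: 6 4-bromo-3-chlorophenol; 3 1-ethenyl-3,5-dimethoxybenzene
Product: 7 3-chloro-4-[(E)-2-(3,5-dimethoxyphenyl)ethenyl]phenol
Conditions: Pd(OAc)2 (cat.), P(o-tol)3, Et3N, DMF, 100 °C
Reagents that add atoms: none
Why: Mizoroki–Heck reaction that is chemoselective for the C–Br over the C–Cl bond, tolerates the free phenol and should give the (E)-alkene.

Step 5
Reactants: 7 3-chloro-4-[(E)-2-(3,5-dimethoxyphenyl)ethenyl]phenol
Product: 8 3-chloro-4-[(E)-2-(3,5-dimethoxyphenyl)ethenyl]phenyl N-isopropylcarbamate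
Conditions: i-PrNCO, Et3N (cat.), CH2Cl2, rt
Reagents that add atoms: isopropyl isocyanate, CC(C)N=C=O
Why: Amine-catalysed addition of the phenol to the isocyanate gives the carbamate that acts as directing group in the next step.

Step 6
Reactants: 8 3-chloro-4-[(E)-2-(3,5-dimethoxyphenyl)ethenyl]phenyl N-isopropylcarbamate
Product: 12 3-chloro-4-[(E)-2-(3,5-dimethoxyphenyl)ethenyl]-2-(trimethylsilyl)phenyl N-isopropylcarbamate, via N-silyl carbamate 9 (not isolated), via aryllithium 10 (not isolated), via bis-silyl carbamate 11 (not isolated)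
Conditions: TMSOTf, TMEDA, Et2O, 0 °C to rt; n-BuLi, TMEDA, −78 °C; TMSCl, −78 °C to rt; aq. NaHSO4
Reagents that add atoms: chlorotrimethylsilane, C[Si](C)(C)Cl
Why: Directed ortho-metalation, in which the N-silylated carbamate and the chlorine together direct lithiation to the carbon between them at −78 °C (below the temperature of LiCl loss and of carbolithiation of the stilbene), TMSCl quenches the aryllithium and the N–Si bond is hydrolysed on work-up.

Step 7
Reactants: 12 3-chloro-4-[(E)-2-(3,5-dimethoxyphenyl)ethenyl]-2-(trimethylsilyl)phenyl N-isopropylcarbamate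
Product: 14 3-chloro-4-[(E)-2-(3,5-dimethoxyphenyl)ethenyl]-2-(trimethylsilyl)phenyl trifluoromethanesulfonate, via silyl phenol 13 (not isolated)
Conditions: DBU, Et2NH, MeCN, 40 °C; then PhNTf2, rt
Reagents that add atoms: N-phenylbis(trifluoromethanesulfonimide), O=S(=O)(N(c1ccccc1)S(=O)(=O)C(F)(F)F)C(F)(F)F
Why: E1cB cleavage of the N-monosubstituted carbamate (the isocyanate is scavenged by Et2NH) and O-triflation of the phenoxide in the same pot should give the ortho-silylaryl triflate, a fluoride-triggered aryne precursor.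

Step 8
Reactants: 14 3-chloro-4-[(E)-2-(3,5-dimethoxyphenyl)ethenyl]-2-(trimethylsilyl)phenyl trifluoromethanesulfonate; 5 4-[(2R,3R)-3-(3,5-dimethoxyphenyl)oxiran-2-yl]-1,2-phenylene dimethanesulfonate
Product: 16 4-[(2S,3S)-4-chloro-3-(3,5-dimethoxyphenyl)-5-[(E)-2-(3,5-dimethoxyphenyl)ethenyl]-2,3-dihydro-1-benzofuran-2-yl]-1,2-phenylene dimethanesulfonate, via aryne 15 (not isolated)
Conditions: CsF, MeCN, rt, 5 in excess (recovered)
Reagents that add atoms: none
Why: Fluoride removes the silyl group of 14 and triflate (a far better leaving group than chloride) departs to give aryne 15; the epoxide oxygen of 5 adds to the aryne carbon remote from chlorine, the resulting O-aryl oxiranium opens at C3 to the 3,5-dimethoxybenzylic cation and the ortho aryl carbanion collapses on it, so that O1–C7a and C3a–C3 form in one operation. The closest known reaction type is the insertion of arynes into the benzylic C–O bond of aryl epoxides, a formal [3+2] annulation that gives 3-aryl-2,3-dihydrobenzofurans. The dihydrofuran ring closes by carbanion–carbocation collapse, formally a 5-exo-trig attack of C3a on the exocyclic benzylic cation at C3. C2 keeps the configuration of the epoxide because its C–O bond is never broken, and C3 is set trans to the C2 aryl group under control of C2, by front-side collapse within the ion pair (retention) and by the lower strain of the trans-2,3-diaryl ring. Two regioselectivities are needed: cleavage of C3–O and not C2–O, secured by the two strongly electron-withdrawing mesylates that make the catechol-bearing carbon the poorer cation site next to the weakly perturbed dimethoxyphenyl carbon, and attack of oxygen at the carbon that becomes C7a, secured by the inductive and steric effect of the C4 chlorine, which places the carbanion next to itself. Mesylates, methyl ethers and the stilbene should be inert to CsF at room temperature.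

Step 9
Reactants: 16 4-[(2S,3S)-4-chloro-3-(3,5-dimethoxyphenyl)-5-[(E)-2-(3,5-dimethoxyphenyl)ethenyl]-2,3-dihydro-1-benzofuran-2-yl]-1,2-phenylene dimethanesulfonate
Product: 17 4-[(2S,3S)-3-(3,5-dimethoxyphenyl)-5-[(E)-2-(3,5-dimethoxyphenyl)ethenyl]-2,3-dihydro-1-benzofuran-2-yl]-1,2-phenylene dimethanesulfonate
Conditions: Pd(OAc)2 (cat.), XPhos, HCO2K, DMF, 80 °C
Reagents that add atoms: none
Why: Palladium-catalysed transfer hydrodehalogenation, in which zerovalent palladium inserts into the C4–Cl bond, formate exchanges and decarboxylates to an arylpalladium hydride and reductive elimination gives C4–H; this catalyst inserts into aryl chlorides much faster than into aryl mesylates and neither stereocentre is touched.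

Step 10
Reactants: 17 4-[(2S,3S)-3-(3,5-dimethoxyphenyl)-5-[(E)-2-(3,5-dimethoxyphenyl)ethenyl]-2,3-dihydro-1-benzofuran-2-yl]-1,2-phenylene dimethanesulfonate
Product: 19 4-[(2S,3S)-3-(3,5-dihydroxyphenyl)-5-[(E)-2-(3,5-dihydroxyphenyl)ethenyl]-2,3-dihydro-1-benzofuran-2-yl]benzene-1,2-diol, via tetraphenol bis-mesylate 18 (not isolated)
Conditions: BBr3, CH2Cl2, −78 °C to rt; MeOH quench, evaporate; then 2 M NaOH, MeOH, argon, 50 °C; HCl to pH 3
Reagents that add atoms: none
Why: BBr3 cleaves the four aryl methyl ethers by bromide attack on the boron-activated methyl groups while the electron-poor mesylated aryl group at C2 suppresses ionisation of the C2–O1 bond, and hydroxide then cleaves the two aryl mesylates under argon; no stereocentre is affected.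

Compound list
1 | 4-bromobenzene-1,2-diol | Oc1ccc(Br)cc1O | starting material
2 | 4-bromo-1,2-phenylene dimethanesulfonate | CS(=O)(=O)Oc1ccc(Br)cc1OS(C)(=O)=O | intermediate
3 | 1-ethenyl-3,5-dimethoxybenzene (3,5-dimethoxystyrene) | C=Cc1cc(OC)cc(OC)c1 | starting material
4 | 4-[(E)-2-(3,5-dimethoxyphenyl)ethenyl]-1,2-phenylene dimethanesulfonate | COc1cc(OC)cc(/C=C/c2ccc(OS(C)(=O)=O)c(OS(C)(=O)=O)c2)c1 | intermediate
5 | 4-[(2R,3R)-3-(3,5-dimethoxyphenyl)oxiran-2-yl]-1,2-phenylene dimethanesulfonate | COc1cc(OC)cc(c1)[C@H]1O[C@@H]1c1ccc(OS(C)(=O)=O)c(OS(C)(=O)=O)c1 | intermediate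
6 | 4-bromo-3-chlorophenol | Oc1ccc(Br)c(Cl)c1 | starting material
7 | 3-chloro-4-[(E)-2-(3,5-dimethoxyphenyl)ethenyl]phenol | COc1cc(OC)cc(/C=C/c2ccc(O)cc2Cl)c1 | intermediate
8 | 3-chloro-4-[(E)-2-(3,5-dimethoxyphenyl)ethenyl]phenyl N-isopropylcarbamate | COc1cc(OC)cc(/C=C/c2ccc(OC(=O)NC(C)C)cc2Cl)c1 | intermediate
9 | N-trimethylsilyl derivative of carbamate 8 | COc1cc(OC)cc(/C=C/c2ccc(OC(=O)N(C(C)C)[Si](C)(C)C)cc2Cl)c1 | intermediate (not isolated)
10 | 2-lithio derivative of 9 (lithium between carbamate and chlorine) | COc1cc(OC)cc(/C=C/c2ccc(OC(=O)N(C(C)C)[Si](C)(C)C)c([Li])c2Cl)c1 | intermediate (not isolated)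
11 | 2-trimethylsilyl derivative of 9 (C- and N-silylated carbamate) | COc1cc(OC)cc(/C=C/c2ccc(OC(=O)N(C(C)C)[Si](C)(C)C)c([Si](C)(C)C)c2Cl)c1 | intermediate (not isolated)
12 | 3-chloro-4-[(E)-2-(3,5-dimethoxyphenyl)ethenyl]-2-(trimethylsilyl)phenyl N-isopropylcarbamate | COc1cc(OC)cc(/C=C/c2ccc(OC(=O)NC(C)C)c([Si](C)(C)C)c2Cl)c1 | intermediate
13 | 3-chloro-4-[(E)-2-(3,5-dimethoxyphenyl)ethenyl]-2-(trimethylsilyl)phenol | COc1cc(OC)cc(/C=C/c2ccc(O)c([Si](C)(C)C)c2Cl)c1 | intermediate (not isolated)
14 | 3-chloro-4-[(E)-2-(3,5-dimethoxyphenyl)ethenyl]-2-(trimethylsilyl)phenyl trifluoromethanesulfonate | COc1cc(OC)cc(/C=C/c2ccc(OS(=O)(=O)C(F)(F)F)c([Si](C)(C)C)c2Cl)c1 | intermediate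
15 | 3-chloro-4-[(E)-2-(3,5-dimethoxyphenyl)ethenyl]benzyne (1,2-didehydrobenzene) | COc1cc(OC)cc(/C=C/C2=C(Cl)C#CC=C2)c1 | intermediate (not isolated)
16 | 4-[(2S,3S)-4-chloro-3-(3,5-dimethoxyphenyl)-5-[(E)-2-(3,5-dimethoxyphenyl)ethenyl]-2,3-dihydro-1-benzofuran-2-yl]-1,2-phenylene dimethanesulfonate | COc1cc(OC)cc(/C=C/c2ccc3c(c2Cl)[C@H](c2cc(OC)cc(OC)c2)[C@@H](c2ccc(OS(C)(=O)=O)c(OS(C)(=O)=O)c2)O3)c1 | intermediate
17 | 4-[(2S,3S)-3-(3,5-dimethoxyphenyl)-5-[(E)-2-(3,5-dimethoxyphenyl)ethenyl]-2,3-dihydro-1-benzofuran-2-yl]-1,2-phenylene dimethanesulfonate | COc1cc(OC)cc(/C=C/c2ccc3c(c2)[C@H](c2cc(OC)cc(OC)c2)[C@@H](c2ccc(OS(C)(=O)=O)c(OS(C)(=O)=O)c2)O3)c1 | intermediate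
18 | 4-[(2S,3S)-3-(3,5-dihydroxyphenyl)-5-[(E)-2-(3,5-dihydroxyphenyl)ethenyl]-2,3-dihydro-1-benzofuran-2-yl]-1,2-phenylene dimethanesulfonate | Oc1cc(O)cc(/C=C/c2ccc3c(c2)[C@H](c2cc(O)cc(O)c2)[C@@H](c2ccc(OS(C)(=O)=O)c(OS(C)(=O)=O)c2)O3)c1 | intermediate (not isolated)
19 | 4-[(2S,3S)-3-(3,5-dihydroxyphenyl)-5-[(E)-2-(3,5-dihydroxyphenyl)ethenyl]-2,3-dihydro-1-benzofuran-2-yl]benzene-1,2-diol | Oc1cc(O)cc(/C=C/c2ccc3c(c2)[C@H](c2cc(O)cc(O)c2)[C@@H](c2ccc(O)c(O)c2)O3)c1 | target

Total step count: 10.
Longest linear sequence: 7 steps (steps 4, 5, 6, 7, 8, 9 and 10).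

Steps most likely to fail

Step 8. The hindered, electron-poor epoxide oxygen may capture the aryne too slowly, so that the aryne is consumed by fluoride, by the stilbene or by itself, or the zwitterion may be diverted by proton transfer to an aryl enol ether. The fallback forms the same two bonds one after the other; it sets out from 5 and comes back at 17. Acid-catalysed hydrolysis of 5 (HClO4 cat., THF/H2O), with water attacking the dimethoxybenzylic carbon with inversion, should give the erythro-diol F1. Trimethyl orthoacetate with pyridinium tosylate converts it into the cyclic orthoacetate F2, acetyl bromide opens this to the acetoxy bromide F3, and K2CO3 in MeOH closes the cis-epoxide F4 (two inversions at one carbon, so the diol configuration is kept). Separately, Horner–Wadsworth–Emmons olefination of commercial 4-bromo-3-iodobenzaldehyde with diethyl (3,5-dimethoxybenzyl)phosphonate and NaH gives the dihalostilbene F5, whose iodide is exchanged with i-PrMgCl·LiCl at −20 °C to the arylmagnesium chloride F6. CuI-catalysed opening of F4 by F6 at the dimethoxybenzylic carbon with inversion forms C3a–C3 and should give the bromoaryl alcohol F7 with the (S,S) arrangement. Intramolecular Ullmann O-arylation (CuI, 1,10-phenanthroline, Cs2CO3, toluene, 110 °C) then forms O1–C7a and gives 17 directly, without chlorine.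

Step 9. Oxidative addition at the doubly ortho-substituted C4–Cl bond may be slow, and the palladium hydride formed from formate may add to the stilbene double bond instead. The fallback replaces the hydride pathway by a boron relay; it sets out from 16 and comes back at 17. Miyaura borylation (Pd2(dba)3, XPhos, B2pin2, KOAc, dioxane, 100 °C) should give the aryl pinacol boronate F8, and iridium-catalysed protodeboronation ([Ir(OMe)(cod)]2 cat., MeOH/THF/H2O, 60 °C) then gives 17 without any metal hydride that could reduce the alkene.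

Step 10. The Lewis acid may hydrobrominate or oligomerise the electron-rich stilbene or open the dihydrofuran during demethylation, and the free catechol may oxidise in the basic second stage. The fallback abandons Lewis-acid ether cleavage for anionic nucleophilic unmasking; it sets out from 17 and comes back at 19, and no new compound is made (F0). Sodium ethanethiolate in DMF at 130 °C under argon should cleave the four methyl ethers by substitution at the methyl carbon and both mesylates by attack at sulfur in one basic operation, followed by acidic work-up.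

Further compounds
F1 | step 8 | 4-[(1R,2S)-2-(3,5-dimethoxyphenyl)-1,2-dihydroxyethyl]-1,2-phenylene dimethanesulfonate | COc1cc(OC)cc(c1)[C@H](O)[C@H](O)c1ccc(OS(C)(=O)=O)c(OS(C)(=O)=O)c1
F2 | step 8 | 4-[(4R,5S)-5-(3,5-dimethoxyphenyl)-2-methoxy-2-methyl-1,3-dioxolan-4-yl]-1,2-phenylene dimethanesulfonate | COc1cc(OC)cc(c1)[C@@H]1OC(C)(OC)O[C@@H]1c1ccc(OS(C)(=O)=O)c(OS(C)(=O)=O)c1
F3 | step 8 | (1R,2R)-1-[3,4-bis(methanesulfonyloxy)phenyl]-2-bromo-2-(3,5-dimethoxyphenyl)ethyl acetate | COc1cc(OC)cc(c1)[C@@H](Br)[C@H](OC(C)=O)c1ccc(OS(C)(=O)=O)c(OS(C)(=O)=O)c1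
F4 | step 8 | 4-[(2R,3S)-3-(3,5-dimethoxyphenyl)oxiran-2-yl]-1,2-phenylene dimethanesulfonate | COc1cc(OC)cc(c1)[C@@H]1O[C@@H]1c1ccc(OS(C)(=O)=O)c(OS(C)(=O)=O)c1
F5 | step 8 | 1-bromo-4-[(E)-2-(3,5-dimethoxyphenyl)ethenyl]-2-iodobenzene | COc1cc(OC)cc(/C=C/c2ccc(Br)c(I)c2)c1
F6 | step 8 | {2-bromo-5-[(E)-2-(3,5-dimethoxyphenyl)ethenyl]phenyl}magnesium chloride | COc1cc(OC)cc(/C=C/c2ccc(Br)c([Mg]Cl)c2)c1
F7 | step 8 | 4-[(1S,2S)-2-{2-bromo-5-[(E)-2-(3,5-dimethoxyphenyl)ethenyl]phenyl}-2-(3,5-dimethoxyphenyl)-1-hydroxyethyl]-1,2-phenylene dimethanesulfonate | COc1cc(OC)cc(/C=C/c2ccc(Br)c(c2)[C@H](c2cc(OC)cc(OC)c2)[C@H](O)c2ccc(OS(C)(=O)=O)c(OS(C)(=O)=O)c2)c1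
F8 | step 9 | 4-[(2S,3S)-3-(3,5-dimethoxyphenyl)-5-[(E)-2-(3,5-dimethoxyphenyl)ethenyl]-4-(4,4,5,5-tetramethyl-1,3,2-dioxaborolan-2-yl)-2,3-dihydro-1-benzofuran-2-yl]-1,2-phenylene dimethanesulfonate | COc1cc(OC)cc(/C=C/c2ccc3c(c2B4OC(C)(C)C(C)(C)O4)[C@H](c2cc(OC)cc(OC)c2)[C@@H](c2ccc(OS(C)(=O)=O)c(OS(C)(=O)=O)c2)O3)c1
F0 | step 10 | none | none
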